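Sunday's first reading of target is 2.32 times Thursday's, for a charge of substrate twice as large, and that ratio is the place to start.

common to all: free catalyst 0.0320 M
- Sunday's: substrate 0.400 M
- Thursday's: substrate 0.200 M
- Tuesday's: substrate 0.110 M; time 4.6 min

- Sunday's run (time / min: [target] / M): 0.77: 0.0423; 1.5: 0.0733; 2.3: 0.0951; 3.1: 0.1135; 3.8: 0.1218; 4.6: 0.1255
- Thursday's run (time / min: [target] / M): 0.77: 0.0182; 1.5: 0.0310; 2.3: 0.0395; 3.1: 0.0453; 3.8: 0.0478; 4.6: 0.0497

(scatter of a reading: 0.001 M)

- Overall: substrate -> target, with free catalyst as catalyst.
- Constant volume, constant temperature.
- What is held in complexes is read along with the free species.
- An order is taken over about fifteen percent of the charge, up and down.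

* the exponent of [substrate] in the starting rate at the charge of the Sunday's run (at the point where two percent of the substrate have become target) (one fixed amount of target, the same in the runs compared)
* target in the Tuesday's run at 4.6 min, as a share of the substrate charged

Turn that ratio into a chord order (an apparent order): the logarithm of the ratio of targets at one time, over the logarithm of the ratio of charges. From the first readings it is 1.22. The second way uses the last readings and gives 1.34.

The two part, so ask what each one holds. Sunday's run gains 0.003700 M over its last interval against 0.0423 M over its first, so the late reading holds the whole bent curve and says little about the start. Take the early chord for the starting exponent, and the late chord for Tuesday's run, which is asked at the same clock time. Scaling Thursday's share by the late chord gives 20.3%.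

But a chord is a mean of the local exponent between two charges, and the exponent asked sits at the top of that span. Two charges give one mean and no tilt, so I commit to 1.22 and 20.3%, knowing that this mean may be off at either end. The forecast gave 1.2 (1 to 1.4) and a share of 19% (16% to 22%), lower than mine, with the order “slightly above first order, and probably easing towards the higher charge”.

The flask gives 0.87 and 17.6%.

    free catalyst + substrate ⇌ catalyst-substrate complex, settled at all times (0.2980 M⁻¹)
    catalyst-substrate complex + substrate ⇌ doubly bound catalyst, settled at all times (41.20 M⁻¹)
    doubly bound catalyst → target + catalyst-substrate complex (3.258 min⁻¹)
    free catalyst → spent catalyst (0.2778 min⁻¹)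
    target → decomposed product (0.1098 min⁻¹)

At equal target, Thursday's rate is 0.42 of Sunday's, a chord of 1.24, yet the exponent at Sunday's charge is lower than that and than 1.22, at 0.87. Tuesday's chord with Thursday's at 4.6 min is 1.58, higher than the late 1.34. The turning of free catalyst into spent catalyst is not the reason for that low exponent, which stands at 0.85 without it. In Tuesday's run, though, the share of target stands at 17.6% because the turning of free catalyst into spent catalyst and the turning of target into decomposed product act together, against 25.8% without the first and 23.9% without the second.

The readings come from a simulation with made-up constants, noise included.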